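**Retrosynthetic overview**

- Feature: the cis-dimethylated C4a–C8a ring fusion, two adjacent quaternary carbons shared by ring A (C1–C4) and ring B (C5–C8), is read as the trace of a diene adding to the tetrasubstituted alkene of a ring A ene-dione.
- Key disconnection: C4a–C5 and C8a–C8 by [4+2] cycloaddition of 2,3-dimethylcyclohex-2-ene-1,4-dione (ring A, preformed) with (E)-1-silyloxybuta-1,3-diene; ring B is closed in that step.
- Ring A afterwards: the C4 carbonyl is removed while C1 is parked as an alcohol; the C1 ketone then goes to the enol triflate, is carbonylated with (R)-solketal, and takes a methyl cuprate at C2.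
- Ring B and end game: C5–O to ketone to enol triflate, Negishi coupling with homoprenylzinc bromide; C1 equilibrated to the trans ester, acetonide cleaved, primary hydroxyl acetylated.

Key step: step 3

Numbering used throughout: decalin C1 (ester carbon), C2 (methyl carbon), C3, C4, C4a and C8a (methylated fusion carbons), C5 (side-chain carbon), C6–C8; β is the face of the two angular methyls, α the other face.

Remark 1 (assumption): the sense of induction of the oxazaborolidinium catalyst on this dienophile cannot be fixed in advance; the (S)-catalyst is written, and its enantiomer is used if it proves to give the mirror-image adduct.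

Remark 2 (assumption): protonation at C1 in step 10 is taken to give the 1,2-cis ester drawn for 16 to 23; any 1,2-trans ester formed is carried along and both converge on 24 in step 16.

**Route**

Step 1
Reactants: 1 2,3-dimethylcyclohex-2-en-1-one
Product: 2 2,3-dimethylcyclohex-2-ene-1,4-dione
Conditions: t-BuOOH (70 % aq., 5 equiv), Rh2(caprolactamate)4 (1 mol %), ClCH2CH2Cl, 40 °C, no base; used at once
Reagents that add atoms: tert-butyl hydroperoxide, CC(C)(C)OO
Why: Allylic oxidation of an enone at its γ-methylene (Kharasch–Sosnovsky-type peroxidation, then Kornblum–DeLaMare collapse) is an established way from cyclohexenones to 2-ene-1,4-diones; the secondary ring C–H should be abstracted before the methyl C–H bonds, and base is left out so that 2 does not tautomerise to 2,3-dimethylhydroquinone.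

Step 2
Reactants: 3 (E)-but-2-enal (crotonaldehyde)
Product: 4 (E)-1-(triisopropylsilyloxy)buta-1,3-diene
Conditions: i-Pr3SiOTf, Et3N, Et2O, 0 → 25 °C
Reagents that add atoms: triisopropylsilyl triflate, CC(C)[Si](OS(=O)(=O)C(F)(F)F)(C(C)C)C(C)C
Why: Soft γ-enolisation of the enal with a silyl triflate and an amine (vinylogous silyl enol ether formation) should give mainly the E diene, which is also the only isomer able to reach the s-cis geometry needed in step 3.

Step 3
Reactants: 2 2,3-dimethylcyclohex-2-ene-1,4-dione; 4 (E)-1-(triisopropylsilyloxy)buta-1,3-diene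
Product: 5 (4aS,5R,8aS)-4a,8a-dimethyl-5-(triisopropylsilyloxy)-2,3,4a,5,8,8a-hexahydronaphthalene-1,4-dione (cis-fused, 5-silyloxy α)
Conditions: (S)-B-o-tolyl oxazaborolidine from (S)-α,α-diphenylprolinol, protonated with Tf2NH (20 mol %), CH2Cl2, −78 → −40 °C
Reagents that add atoms: none
Why: Proposed new method: the protonated oxazaborolidine binds one carbonyl of the symmetric ene-dione 2, and the electron-rich diene 4 adds suprafacially to the tetrasubstituted C4a=C8a alkene in a concerted but asynchronous [4+2] cycloaddition, its unsubstituted terminus (C8) bonding to the alkene carbon β to the bound carbonyl (C8a) and its oxygenated terminus (C5) to C4a. The closest known reactions are oxazaborolidinium-catalysed Diels–Alder additions of silyloxy dienes to methyl-substituted 1,4-benzoquinones and the thermal additions of 1-oxygenated butadienes to 2,3-dialkyl 2-ene-1,4-diones and 2,3-dimethylmaleic anhydride; what is new is asymmetric catalysis on a tetrasubstituted, non-quinoid alkene. Ring B is closed by the cycloaddition itself as a cyclohexene, C4a–C5 and C8a–C8 being formed in the same step. C4a and C8a come out cis because addition to a ring alkene is suprafacial, C5 is set by the carbonyl-endo transition state of the E diene (silyloxy group anti to the angular methyls), and the absolute configuration is set by the catalyst, which screens one face of the bound enone. The step needs only endo and facial selectivity, since the symmetry of 2 removes regiochemistry, and it needs cycloaddition to outrun enolisation of 2 to 2,3-dimethylhydroquinone and protodesilylation of 4, for which the double carbonyl activation of the alkene, the low temperature and the non-nucleophilic triflimide counter-ion are relied on.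

Step 4
Reactants: 5 Diels–Alder adduct
Product: 6 (4aS,5R,8aS)-4a,8a-dimethyl-5-(triisopropylsilyloxy)octahydronaphthalene-1,4-dione (cis-decalin-1,4-dione, 5-silyloxy α)
Conditions: H2 (1 atm), Pd/C (10 %), EtOAc, 25 °C
Reagents that add atoms: none
Why: Heterogeneous catalytic hydrogenation of the cis-disubstituted C6=C7 alkene should leave ketones and silyl ether untouched, removes any retro-Diels–Alder pathway, and gives the all-chair cis-decalin whose conformation is used in steps 5 and 10.

Step 5
Reactants: 6 cis-decalin-1,4-dione
Product: 7 1β-hydroxy-4a,8a-dimethyl-5α-(triisopropylsilyloxy)-cis-decalin-4-one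
Conditions: LiAlH(Ot-Bu)3 (1.1 equiv), THF, −78 → −20 °C
Reagents that add atoms: none
Why: Sterically controlled hydride reduction: the C4 carbonyl is screened by the gauche C5 silyloxy group on the neighbouring quaternary carbon, so the bulky alkoxyaluminium hydride should take the C1 carbonyl, entering anti to the axial C4a methyl; the C1 carbinol centre is destroyed again in step 7, so its configuration does not matter.

Step 6
Reactants: 7 hydroxy ketone
Product: 9 4a,8a-dimethyl-5α-(triisopropylsilyloxy)-cis-decalin-1β-ol, via C4 hydrazone 8 (not isolated)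
Conditions: N2H4·H2O, AcOH (cat.), EtOH, 80 °C; evaporate; then KOt-Bu, DMSO, 25 → 60 °C
Reagents that add atoms: none
Why: Wolff–Kishner reduction run on the preformed hydrazone with KOt-Bu in DMSO should remove the hindered C4 carbonyl at moderate temperature, where the silyl ether and the free alcohol survive; no stereocentre is formed.

Step 7
Reactants: 9 alcohol
Product: 10 4a,8a-dimethyl-5α-(triisopropylsilyloxy)-cis-decalin-1-one
Conditions: Dess–Martin periodinane, NaHCO3, CH2Cl2, 25 °C
Reagents that add atoms: none
Why: Dess–Martin oxidation of the secondary alcohol under buffered conditions returns the C1 ketone, now the only carbonyl group of the molecule.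

Step 8
Reactants: 10 ketone
Product: 12 4a,8a-dimethyl-5α-(triisopropylsilyloxy)-cis-3,4,4a,5,6,7,8,8a-octahydronaphthalen-1-yl triflate, via potassium enolate 11 (not isolated)
Conditions: KN(SiMe3)2, THF, −78 °C; then N-(5-chloro-2-pyridyl)triflimide, −78 → 0 °C
Reagents that add atoms: N-(5-chloro-2-pyridyl)bis(trifluoromethanesulfonimide), O=S(=O)(N(c1ccc(Cl)cn1)S(=O)(=O)C(F)(F)F)C(F)(F)F
Why: Kinetic enolate O-triflation: C8a is quaternary, so the ketone can enolise only towards C2 and a single enol triflate is possible.

Step 9
Reactants: 12 enol triflate; 13 (R)-solketal [(R)-(2,2-dimethyl-1,3-dioxolan-4-yl)methanol]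
Product: 14 ester of (R)-solketal with 4a,8a-dimethyl-5α-(triisopropylsilyloxy)-cis-3,4,4a,5,6,7,8,8a-octahydronaphthalene-1-carboxylic acid (C1=C2 enoate)
Conditions: Pd(OAc)2 (5 mol %), Ph2P(CH2)3PPh2 (6 mol %), CO (1 atm), 13 (3 equiv), Et3N, DMF, 60 °C
Reagents that add atoms: carbon monoxide, [C-]#[O+]
Why: Palladium-catalysed alkoxycarbonylation of an alkenyl triflate (oxidative addition, CO insertion, alcoholysis of the acyl palladium) installs the ester carbon at C1 and the glycerol unit in one step; the solketal stereocentre is not touched, its primary oxygen becoming the ester oxygen.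

Step 10
Reactants: 14 enoate
Product: 16 ester of (R)-solketal with 2α,4a,8a-trimethyl-5α-(triisopropylsilyloxy)-cis-decalin-1α-carboxylic acid, via silyl ketene acetal 15 (not isolated)
Conditions: Me2CuLi (from MeLi and CuBr·SMe2, 3 equiv), Me3SiCl, THF, −78 → −30 °C; then aq. NH4Cl
Reagents that add atoms: lithium dimethylcuprate, [Li+].C[Cu-]C (made in the flask from methyllithium, [Li]C, and CuBr·SMe2)
Why: Silyl-chloride-accelerated cuprate conjugate addition to a cyclohexenecarboxylate: the equatorial C5 silyloxy group holds the cis-decalin in the chair–chair form with C8 axial on ring A, chair-like axial delivery of methyl to C2 then comes from the α face, and attack on the β face would need a boat whose flagpole position clashes with the axial C4a methyl, so the C2 methyl should end up anti to the angular methyls; C1 is only protonated here and is corrected in step 16.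

Step 11
Reactants: 16 silyl ether
Product: 17 ester of (R)-solketal with 5α-hydroxy-2α,4a,8a-trimethyl-cis-decalin-1α-carboxylic acid
Conditions: HF·pyridine, pyridine, THF, 0 → 25 °C
Reagents that add atoms: none
Why: Fluoride cleavage of the silyl ether under buffered acidic conditions should leave the ester, the acetonide and C1 alone and forms no alkoxide that could lactonise onto the C1 ester.

Step 12
Reactants: 17 alcohol
Product: 18 ester of (R)-solketal with 2α,4a,8a-trimethyl-5-oxo-cis-decalin-1α-carboxylic acid
Conditions: Dess–Martin periodinane, NaHCO3, CH2Cl2, 25 °C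
Reagents that add atoms: none
Why: Dess–Martin oxidation gives the C5 ketone; since C4 is already a methylene group, no 1,3-dicarbonyl unit prone to retro-Claisen cleavage arises.

Step 13
Reactants: 18 ketone
Product: 20 ester of (R)-solketal with 2α,4a,8a-trimethyl-5-(trifluoromethanesulfonyloxy)-cis-1,2,3,4,4a,7,8,8a-octahydronaphthalene-1α-carboxylic acid, via potassium enolate 19 (not isolated)
Conditions: KN(SiMe3)2 (1.05 equiv), THF, −78 °C; then N-(5-chloro-2-pyridyl)triflimide, −78 °C
Reagents that add atoms: N-(5-chloro-2-pyridyl)bis(trifluoromethanesulfonimide), O=S(=O)(N(c1ccc(Cl)cn1)S(=O)(=O)C(F)(F)F)C(F)(F)F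
Why: Kinetic enolate O-triflation: C4a is quaternary, so the ketone enolises only towards C6, its α-hydrogen is removed before the hindered ester α-hydrogen at C1, and cold, fast trapping should forestall Claisen-type attack of the enolate on the ester.

Step 14
Reactants: 21 5-bromo-2-methylpent-2-ene
Product: 22 (4-methylpent-3-en-1-yl)zinc bromide (THF solution, LiCl complex)
Conditions: Zn dust (activated with BrCH2CH2Br and Me3SiCl), LiCl, THF, 40 °C
Reagents that add atoms: zinc, [Zn]
Why: Direct insertion of LiCl-activated zinc into a primary alkyl bromide gives the alkylzinc halide, and the trisubstituted alkene is inert to it.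

Step 15
Reactants: 20 enol triflate; 22 (4-methylpent-3-en-1-yl)zinc bromide
Product: 23 ester of (R)-solketal with (1R,2R,4aR,8aR)-2,4a,8a-trimethyl-5-(4-methylpent-3-en-1-yl)-1,2,3,4,4a,7,8,8a-octahydronaphthalene-1-carboxylic acid (C1 epimer of the target series)
Conditions: Pd(dppf)Cl2 (5 mol %), THF, 50 °C
Reagents that add atoms: none
Why: Negishi sp2–sp3 cross-coupling of an alkenyl triflate with a primary alkylzinc bromide; the bidentate ferrocenyl diphosphine favours reductive elimination over β-hydride elimination, and ester and acetonide are tolerated.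

Step 16
Reactants: 23 cis ester
Product: 24 ester of (R)-solketal with (1S,2R,4aR,8aR)-2,4a,8a-trimethyl-5-(4-methylpent-3-en-1-yl)-1,2,3,4,4a,7,8,8a-octahydronaphthalene-1-carboxylic acid
Conditions: KOt-Bu (0.3 equiv), t-BuOH/THF, 40 °C
Reagents that add atoms: none
Why: Base-mediated epimerisation through the ester enolate (thermodynamic control): with C5 now sp2 the ring system can take the chair in which C1 ester and C2 methyl are both equatorial only in the 1,2-trans isomer, whereas the cis isomer must set one of them syn-axial to a ring-fusion carbon substituent, so the equilibrium should lie on the side of the (1S) ester, and tert-butoxide does not transesterify this hindered ester.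

Step 17
Reactants: 24 acetonide
Product: 25 (S)-2,3-dihydroxypropyl (1S,2R,4aR,8aR)-2,4a,8a-trimethyl-5-(4-methylpent-3-en-1-yl)-1,2,3,4,4a,7,8,8a-octahydronaphthalene-1-carboxylate
Conditions: AcOH/H2O (4:1), 40 °C
Reagents that add atoms: none
Why: Mild acid hydrolysis of the isopropylidene acetal should not protonate the trisubstituted alkenes, and the hindered acyl group is slow to migrate to the secondary hydroxyl.

Step 18
Reactants: 25 diol
Product: 26 (S)-3-acetoxy-2-hydroxypropyl (1S,2R,4aR,8aR)-2,4a,8a-trimethyl-5-(4-methylpent-3-en-1-yl)-1,2,3,4,4a,7,8,8a-octahydronaphthalene-1-carboxylate (target)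
Conditions: AcCl (1.05 equiv), 2,4,6-collidine, CH2Cl2, −78 °C
Reagents that add atoms: acetyl chloride, CC(=O)Cl
Why: Selective acylation of the primary hydroxyl of a 1,2-diol with an acid chloride and a hindered pyridine base at low temperature, the secondary hydroxyl reacting much more slowly, completes the target.

**Compound list**

1 | 2,3-dimethylcyclohex-2-en-1-one | CC1=C(C)C(=O)CCC1 | starting material
2 | 2,3-dimethylcyclohex-2-ene-1,4-dione | CC1=C(C)C(=O)CCC1=O | intermediate
3 | (E)-but-2-enal (crotonaldehyde) | C/C=C/C=O | starting material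
4 | (E)-1-(triisopropylsilyloxy)buta-1,3-diene | C=C/C=C/O[Si](C(C)C)(C(C)C)C(C)C | intermediate
5 | (4aS,5R,8aS)-4a,8a-dimethyl-5-(triisopropylsilyloxy)-2,3,4a,5,8,8a-hexahydronaphthalene-1,4-dione | O=C1CCC(=O)[C@]2(C)[C@H](O[Si](C(C)C)(C(C)C)C(C)C)C=CC[C@]12C | intermediate
6 | (4aS,5R,8aS)-4a,8a-dimethyl-5-(triisopropylsilyloxy)octahydronaphthalene-1,4-dione | O=C1CCC(=O)[C@]2(C)[C@H](O[Si](C(C)C)(C(C)C)C(C)C)CCC[C@]12C | intermediate
7 | 1β-hydroxy-4a,8a-dimethyl-5α-(triisopropylsilyloxy)-cis-decalin-4-one | O[C@H]1CCC(=O)[C@]2(C)[C@H](O[Si](C(C)C)(C(C)C)C(C)C)CCC[C@]12C | intermediate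
8 | C4 hydrazone of 7 | O[C@H]1CCC(=NN)[C@]2(C)[C@H](O[Si](C(C)C)(C(C)C)C(C)C)CCC[C@]12C | intermediate
9 | 4a,8a-dimethyl-5α-(triisopropylsilyloxy)-cis-decalin-1β-ol | O[C@H]1CCC[C@]2(C)[C@H](O[Si](C(C)C)(C(C)C)C(C)C)CCC[C@]12C | intermediate
10 | 4a,8a-dimethyl-5α-(triisopropylsilyloxy)-cis-decalin-1-one | O=C1CCC[C@]2(C)[C@H](O[Si](C(C)C)(C(C)C)C(C)C)CCC[C@]12C | intermediate
11 | potassium enolate of 10 (C1=C2) | [K+].[O-]C1=CCC[C@]2(C)[C@H](O[Si](C(C)C)(C(C)C)C(C)C)CCC[C@]12C | intermediate
12 | C1 enol triflate of 10 | O=S(=O)(OC1=CCC[C@]2(C)[C@H](O[Si](C(C)C)(C(C)C)C(C)C)CCC[C@]12C)C(F)(F)F | intermediate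
13 | (R)-solketal | CC1(C)OC[C@H](O1)CO | starting material
14 | (R)-solketal ester of the C1=C2 unsaturated acid, 5α-silyloxy | CC1(C)OC[C@H](O1)COC(=O)C2=CCC[C@]3(C)[C@H](O[Si](C(C)C)(C(C)C)C(C)C)CCC[C@]23C | intermediate
15 | trimethylsilyl ketene acetal of 16 | CC1(C)OC[C@H](O1)COC(O[Si](C)(C)C)=C2[C@H](C)CC[C@]3(C)[C@H](O[Si](C(C)C)(C(C)C)C(C)C)CCC[C@]23C | intermediate
16 | (R)-solketal ester, 2α-methyl, 1α-ester, 5α-silyloxy cis-decalin | CC1(C)OC[C@H](O1)COC(=O)[C@@H]2[C@H](C)CC[C@]3(C)[C@H](O[Si](C(C)C)(C(C)C)C(C)C)CCC[C@]23C | intermediate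
17 | (R)-solketal ester, 2α-methyl, 1α-ester, 5α-hydroxy cis-decalin | CC1(C)OC[C@H](O1)COC(=O)[C@@H]2[C@H](C)CC[C@]3(C)[C@H](O)CCC[C@]23C | intermediate
18 | (R)-solketal ester, 2α-methyl, 1α-ester, 5-oxo cis-decalin | CC1(C)OC[C@H](O1)COC(=O)[C@@H]2[C@H](C)CC[C@]3(C)C(=O)CCC[C@]23C | intermediate
19 | potassium enolate of 18 (C5=C6) | [K+].CC1(C)OC[C@H](O1)COC(=O)[C@@H]2[C@H](C)CC[C@]3(C)C([O-])=CCC[C@]23C | intermediate
20 | C5 enol triflate of 18 | CC1(C)OC[C@H](O1)COC(=O)[C@@H]2[C@H](C)CC[C@]3(C)C(OS(=O)(=O)C(F)(F)F)=CCC[C@]23C | intermediate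
21 | 5-bromo-2-methylpent-2-ene | CC(C)=CCCBr | starting material
22 | (4-methylpent-3-en-1-yl)zinc bromide | CC(C)=CCC[Zn]Br | intermediate
23 | (R)-solketal ester of the (1R,2R,4aR,8aR) acid (C1 epimer) | CC1(C)OC[C@H](O1)COC(=O)[C@@H]2[C@H](C)CC[C@]3(C)C(CCC=C(C)C)=CCC[C@]23C | intermediate
24 | (R)-solketal ester of the (1S,2R,4aR,8aR) acid | CC1(C)OC[C@H](O1)COC(=O)[C@H]2[C@H](C)CC[C@]3(C)C(CCC=C(C)C)=CCC[C@]23C | intermediate
25 | (S)-2,3-dihydroxypropyl (1S,2R,4aR,8aR) ester | OC[C@H](O)COC(=O)[C@H]1[C@H](C)CC[C@]2(C)C(CCC=C(C)C)=CCC[C@]12C | intermediate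
26 | (S)-3-acetoxy-2-hydroxypropyl (1S,2R,4aR,8aR)-2,4a,8a-trimethyl-5-(4-methylpent-3-en-1-yl)-1,2,3,4,4a,7,8,8a-octahydronaphthalene-1-carboxylate | CC(=O)OC[C@H](O)COC(=O)[C@H]1[C@H](C)CC[C@]2(C)C(CCC=C(C)C)=CCC[C@]12C | target

**Step count**

Total: 18 steps. Longest linear sequence: 16 steps (1, 3 to 13, 15 to 18, from compound 1).

**Steps most likely to fail**

Step 3 (Proposed new method). What may go wrong: cycloaddition at the tetrasubstituted alkene may be too slow, so that acid-promoted enolisation of the ene-dione to the hydroquinone and loss of the silyl diene take over, or the catalyst may discriminate the faces poorly. The fallback sets out from 2 and 4 and uses known chemistry. Uncatalysed cycloaddition under high pressure (CH2Cl2, about 12 kbar, 25 °C), a known reaction type for 1-oxygenated dienes and 2,3-dialkyl ene-diones, gives the racemic endo adduct, that is 5 together with the enantiomeric adduct F1. The two are separated by preparative chromatography on a chiral stationary phase (amylose tris(3,5-dimethylphenylcarbamate)), F1 is set aside, and the route is rejoined at 5.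

Step 10. What may go wrong: facial selectivity at C2 may erode if the bulky cuprate avoids the axial path next to the C8 methylene, and addition to the hindered enoate may be slow. The fallback sets out from 14 and delivers the carbon from the C5 oxygen, which sits on the α face, through a temporary silicon tether. HF·pyridine in THF frees the hydroxy enoate F2. ClSiMe2CH2Br, Et3N and DMAP in CH2Cl2 give the (bromomethyl)dimethylsilyl ether F3. Bu3SnH (slow addition) with AIBN in benzene at 80 °C generates the α-silyl radical, which can reach the β-carbon C2 of the enoate only from the α face and closes to the bridged siloxane F4. Bu4NF in DMF at 70 °C then cleaves Si–O and protodesilylates Si–C, leaving the C2 methyl and the C5 hydroxyl, and the route is rejoined at 17 (C1 is corrected in step 16 as before).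

Step 5. What may go wrong: the hydride may not tell the two ketones apart well enough, or may reduce both. The fallback sets out from 6 and differentiates them intramolecularly. HF·pyridine frees the C5 hydroxyl, which can reach only the C1 carbonyl and closes to the bridged hemiketal F5. HC(OMe)3, MeOH and camphorsulfonic acid give the mixed methyl ketal F6. Hydrazine hydrate in EtOH, then KOt-Bu in DMSO, remove the now unique C4 carbonyl through the hydrazone F7 to give the deoxygenated ketal F8. Aqueous HCl in THF releases the hydroxy ketone F9, and i-Pr3SiOTf with 2,6-lutidine in CH2Cl2 returns the silyl ether, rejoining the route at 10.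

**Further compounds**

F1 | step 3 | (4aR,5S,8aR)-4a,8a-dimethyl-5-(triisopropylsilyloxy)-2,3,4a,5,8,8a-hexahydronaphthalene-1,4-dione (enantiomer of 5) | O=C1CCC(=O)[C@@]2(C)[C@@H](O[Si](C(C)C)(C(C)C)C(C)C)C=CC[C@@]12C
F2 | step 10 | (R)-solketal ester of the C1=C2 unsaturated acid, 5α-hydroxy | CC1(C)OC[C@H](O1)COC(=O)C2=CCC[C@]3(C)[C@H](O)CCC[C@]23C
F3 | step 10 | (bromomethyl)dimethylsilyl ether of F2 | CC1(C)OC[C@H](O1)COC(=O)C2=CCC[C@]3(C)[C@H](O[Si](C)(C)CBr)CCC[C@]23C
F4 | step 10 | bridged siloxane with C2α–CH2–SiMe2–O–C5 | CC1(C)OC[C@H](O1)COC(=O)[C@@H]2[C@H]4CC[C@]3(C)[C@H](O[Si](C)(C)C4)CCC[C@]23C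
F5 | step 5 | bridged hemiketal (C5–O–C1), C4 ketone | O[C@]12CCC(=O)[C@]3(C)[C@H](O1)CCC[C@]23C
F6 | step 5 | mixed methyl ketal of F5 | CO[C@]12CCC(=O)[C@]3(C)[C@H](O1)CCC[C@]23C
F7 | step 5 | C4 hydrazone of F6 | CO[C@]12CCC(=NN)[C@]3(C)[C@H](O1)CCC[C@]23C
F8 | step 5 | C4-deoxygenated methyl ketal | CO[C@]12CCC[C@]3(C)[C@H](O1)CCC[C@]23C
F9 | step 5 | 5α-hydroxy-4a,8a-dimethyl-cis-decalin-1-one | O=C1CCC[C@]2(C)[C@H](O)CCC[C@]12C
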